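Compare the last readings of the two earlier runs: winter holds more target than spring, yet each has lost about the same share, 26.4% and 26.1%, to something that is neither starting material nor target.

common to all: starting material 0.63 M

| run | reagent in the second phase | remark | time | volume of the second phase over the first |
|---|---|---|---|---|
| spring | 1.1 M | run made earlier |  |  |
| winter | 1.8 M | run made earlier |  |  |
| flask | 0.819 M |  | 5.0 min | 2.0 |

| run | time / min | target / % | starting material / % |
|---|---|---|---|
| spring | 0.417 | 0.5 | 96.4 |
| spring | 1.00 | 8.7 | 90.0 |
| spring | 2.00 | 20.2 | 71.9 |
| spring | 5.00 | 40.8 | 32.8 |
| winter | 0.667 | 7.9 | 93.8 |
| winter | 2.00 | 32.8 | 59.3 |
| winter | 3.00 | 45.6 | 39.4 |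
| winter | 5.00 | 56.7 | 17.2 |

(standard deviation of a reading: 1 percentage point)

- in the second phase: reagent in the second phase; everything else is in the first
- charges count per volume of the first phase; a concentration in a rate is the amount of a species over the volume of its own phase; every rate counts per litre of the first phase
- the earlier runs hold the two phases in the same ratio of volumes as the flask asked about

- Sunday's: doubling the amount of reagent in the second phase, all else as stated
- Wednesday's: doubling the transfer coefficient of the reagent in the second phase, all else as stated

- amount of target at 5.0 min, in percent of the starting material charged
- the change that raises the amount of target at 5.0 min, in percent of the starting material charged most ("none" if none brings more than 2 percentage points) (Sunday's / Wednesday's / none)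
- amount of target at 5.0 min, in percent of the starting material charged, after Sunday's

Build the flask one process at a time, in shares of the charge. Begin with the main step. The late fall of starting material gives a loss constant (pseudo-first-order) of 0.262 /min in spring and 0.413 /min in winter, and per molar of reagent charged these average 0.234 /M/min. Run at that rate from the start, this first reckoning gives the flask 61.6% target.

Now add the delay at the start, which I read as reagent still arriving. Both curves point back to a delay of 0.736 min, so the reckoning leaves the flask 44.2% starting material and lowers target to 55.8%.

Then add the missing share. Replace each curve by its mean: starting material halfway between its ends, target at half its end value. Define the side constant as the missing share divided by time, both means and the starting charge. The readings give 0.619 /M/min in spring and 0.499 /M/min in winter; carry their mean, 0.559 /M/min. Multiplied by charge, time, the mean of starting material and 0.5, it gives the flask a side number of 0.635, and the reckoned target is the consumed share over one plus that number: 34.1%. Doubled reagent gives 19.6% left and 52.7% target. Halving the delay for Wednesday's gives 41.2% left and 36.2% target.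

The forecast says 32%, a little below my figure, then Sunday's and 53%, reading the loss “as target reacting with starting material”.

The flask gives 32.1%. Sunday's adds 23 percentage points and reaches 54.8%, while Wednesday's adds 6.1 points.

    starting material + reagent in the reaction phase → target (k = 0.0156 /M/s)
    reagent in the reaction phase ⇌ dormant form (K = 6.25, k = 0.00276 /s)
    starting material + target → side product (k = 0.00492 /M/s)
    reagent in the reaction phase ⇌ reagent in the second phase, rate k4*([reagent in the reaction phase] - [reagent in the second phase]/K4) per volume of the first phase (partition coefficient = 0.630, kL = 0.00615 /s)

At 2.50 min the flask held 72.9% starting material and 20.1% target, against my means of 72.1% and 17.1%. For the neighbour with 0.25 M starting material, keeping the flask's reckoned fall of starting material, the side constant gives a side number of 0.252 and 44.6% target; that neighbour gives 47.8%. The flask is not at rest at 5.0 min, with 46% starting material remaining. By 50.0 min the flask's starting material is down to 0.136%, target has gained 5.7 points to reach 37.8%, and side product, each counted as two, stands at 62.1%.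

The readings were computed for an exercise, and the scatter is random.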